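(The readings stem from a simulated flask with constants of no real substance.)

The rate constants are unknown, so start from what the plateaus give. The reckoning below is my own.

| flask | free monomer | transfer agent | protic impurity | pre-initiator | remark | time |
|---|---|---|---|---|---|---|
| dusk | 2 M | 0.084 M | 0.10 M | 0.5 mol% | run made earlier |  |
| winter | 2 M | 0.13 M | 0.10 M | 0.5 mol% | run made earlier |  |
| noon | 2 M | 0.060 M | 0.15 M | 0.5 mol% | run made earlier |  |
| flask | 2.0 M | 0.0600 M | 0.100 M | 0.5 mol% |  | 1.5 h |

| run | time / min | monomer in chains / % | free monomer / % |
|---|---|---|---|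
| dusk | 5.00 | 4 | 93 |
| dusk | 15.0 | 13 | 85 |
| dusk | 25.0 | 16 | 80 |
| dusk | 40.0 | 18 | 79 |
| dusk | 50.0 | 19 | 77 |
| winter | 5.00 | 4 | 91 |
| winter | 15.0 | 8 | 83 |
| winter | 25.0 | 11 | 80 |
| winter | 40.0 | 13 | 86 |
| winter | 50.0 | 14 | 84 |
| noon | 4.00 | 3 | 92 |
| noon | 8.00 | 6 | 88 |
| noon | 15.0 | 14 | 79 |
| noon | 30.0 | 20 | 74 |
| noon | 50.0 | 21 | 68 |

(standard deviation of a reading: 2 percentage points)

- the average divides the monomer in chains by the number of chains begun, living and dead together
- the analysis behind the earlier runs scatters by 2 percentage points, standard deviation
- the earlier runs do not show the number of chains; that part of a forecast is a guess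

1. average number of monomer units in a chain (chains begun, living or dead) at 1.5 h
2. part of the free monomer that has reacted at 1.5 h

Count one free monomer taken per protic impurity, a share 5.00% of the charge in dusk, winter and the flask. Call f the fraction left: the free monomer not in chains, as a share of what the impurity leaves. Assume chains take free monomer in proportion to what is there (pseudo-first-order) and stop in proportion to c(transfer agent). Then the stopping load should match across runs of equal loading:

S = −c(transfer agent) · ln f

From each run's last reading of monomer in chains:

dusk 0.0187 M, winter 0.0207 M, noon 0.0155 M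

Winter reads highest, and its load puts the upper end of my bracket for the flask's reacted share at 32.7%. Noon reads lowest, and its load puts the lower end at 26.6%. Tighten with the mean load:

0.0183 M, so c = 30.0%

Guess one chain per pre-initiator, 0.0100 M. Then dp runs from 43.1 to 55.5, with 50.0 at the mean load.

The forecast says c 30% and dp 30, adding: “Chain count is a guess”. Its c stands inside my bracket, and its dp stands below my range.

The flask gives c 31.0% and dp 51.9, both inside.

    free monomer + initiator → living end + monomer in chains (k = 1.66 M⁻¹ min⁻¹)
    free monomer + living end → monomer in chains + living end, rate k2*[living end]*[free monomer] (k = 4.36 M⁻¹ min⁻¹)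
    living end + transfer agent → dead chain (kL = 2.54 M⁻¹ min⁻¹)
    pre-initiator → initiator (k = 0.117 min⁻¹)
    protic impurity + free monomer → quenched substrate (k = 0.278 M⁻¹ min⁻¹)

Free monomer at 69.0% gives the flask a load of 0.0192 M, above the mean load of 0.0183 M. Now take the neighbouring flask, the same flask with 0.2 mol% of pre-initiator, and scale the mean load with the loading:

S = 0.00732 M, so c = 15.9%

The neighbouring flask gives 15.8%.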